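Everything rests on cutting the decalin at C1–C2 and C5–C10. Ring A holds the C3=C4 alkene with methyl groups on C4 and on the neighbouring fusion carbon C5, which is the retron for a C2–C5 diene adding to a C1=C10 vinyl ketone whose carbonyl is C9 of ring B. One catalytic enantioselective intramolecular Diels–Alder reaction of an achiral open-chain (7E)-trienone, a vinyl ketone tethered by three methylenes to a 1,1,2-trisubstituted diene, therefore closes rings A and B and fixes C5; C10 is then brought to the trans fusion by base. The C9 ketone afterwards directs quaternisation of C8 and becomes the C9 methyl, and the arene introduced with C11 is oxidised and ring-contracted to the cyclopentenone.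

Key step: step 8

Numbering: decalin carbons C1–C10 (C5 and C10 are the fusion carbons, C8 is the quaternary carbon bearing C11, C9 is the CH–CH3 carbon); cyclopentenone carbons C1' (C=O), C2' (C–OMe), C3' (=CH), C4' (C(OH)CO2Me), C5' (CH bearing C11).
Assumption 1: the catalyst enantiomer used is the one that gives the (4aS) series in the endo closure; this sense must be confirmed on adduct 14, and both mirror-image catalysts are accessible from diphenylprolinol.
Assumption 2: the trans relationship between the C4' hydroxyl and the C5' side chain is taken to be the thermodynamically preferred one at the epimerisable C5'; C4' is not expected to be biased by the remote decalin.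

Step 1
Reactants: 1 2-(3-chloropropyl)-1,3-dioxolane; 2 ethyl but-2-ynoate
Product: 6 ethyl (2E)-6-(1,3-dioxolan-2-yl)-2,3-dimethylhex-2-enoate, via Grignard reagent 3 (not isolated), via alkylcopper reagent 4 (not isolated), via alkenylcopper adduct 5 (not isolated)
Conditions: Mg, THF, 50 °C; CuBr·SMe2, THF, −40 °C; 2, −78 °C; MeI, HMPA, −78 to −30 °C
Reagents that add atoms: iodomethane, CI
Why: syn carbocupration of the ynoate by the alkylcopper reagent (conjugate carbometalation) puts the tether and copper on the same side, and the α-cuprio ester, configurationally stable at low temperature, is C-methylated with retention, so the tetrasubstituted alkene should form as the (E) isomer with the tether trans to the ester.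

Step 2
Reactants: 6 ethyl (2E)-6-(1,3-dioxolan-2-yl)-2,3-dimethylhex-2-enoate
Product: 7 (2E)-6-(1,3-dioxolan-2-yl)-2,3-dimethylhex-2-en-1-ol
Conditions: i-Bu2AlH, CH2Cl2, −78 °C; aq. potassium sodium tartrate
Reagents that add atoms: none
Why: 1,2-reduction of the conjugated ester by the aluminium hydride gives the allylic alcohol without touching the acetal or the alkene geometry.

Step 3
Reactants: 7 (2E)-6-(1,3-dioxolan-2-yl)-2,3-dimethylhex-2-en-1-ol
Product: 8 (2E)-6-(1,3-dioxolan-2-yl)-2,3-dimethylhex-2-enal
Conditions: MnO2, CH2Cl2, rt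
Reagents that add atoms: none
Why: heterogeneous allylic oxidation under neutral conditions stops at the enal and leaves the alkene geometry intact.

Step 4
Reactants: 8 (2E)-6-(1,3-dioxolan-2-yl)-2,3-dimethylhex-2-enal
Product: 9 2-[(4E)-4,5-dimethylhepta-4,6-dien-1-yl]-1,3-dioxolane
Conditions: Ph3PCH3Br, KOtBu, THF, 0 °C to rt
Reagents that add atoms: methyltriphenylphosphonium bromide, C[P+](c1ccccc1)(c1ccccc1)c1ccccc1.[Br-]
Why: Wittig methylenation of the enal adds the terminal vinyl carbon and so completes the 1,1,2-trisubstituted diene.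

Step 5
Reactants: 9 2-[(4E)-4,5-dimethylhepta-4,6-dien-1-yl]-1,3-dioxolane
Product: 10 (5E)-5,6-dimethylocta-5,7-dienal
Conditions: 1 M HCl, THF, rt
Reagents that add atoms: water, O
Why: acid-catalysed acetal hydrolysis in dilute aqueous acid frees the aldehyde, while the diene, which needs much stronger acid to be protonated, should survive.

Step 6
Reactants: 10 (5E)-5,6-dimethylocta-5,7-dienal; 11 vinylmagnesium bromide
Product: 12 (7E)-7,8-dimethyldeca-1,7,9-trien-3-ol (racemic)
Conditions: THF, −78 to 0 °C; H2O
Reagents that add atoms: none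
Why: Grignard 1,2-addition to the aldehyde; the carbinol centre formed is removed in the next step.

Step 7
Reactants: 12 (7E)-7,8-dimethyldeca-1,7,9-trien-3-ol
Product: 13 (7E)-7,8-dimethyldeca-1,7,9-trien-3-one
Conditions: Dess–Martin periodinane, pyridine, CH2Cl2, 0 °C
Reagents that add atoms: none
Why: Dess–Martin oxidation of the secondary allylic alcohol is fast and neutral at 0 °C, so the polymerisation-prone vinyl ketone can be filtered through silica and used at once, before uncatalysed cyclisation sets in.

Step 8
Reactants: 13 (7E)-7,8-dimethyldeca-1,7,9-trien-3-one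
Product: 14 (4aS,8aS)-4a,5-dimethyl-3,4,4a,7,8,8a-hexahydronaphthalen-1(2H)-one (cis-fused adduct)
Conditions: tetrahydro-1-(2-methylphenyl)-3,3-diphenyl-1H,3H-pyrrolo[1,2-c][1,3,2]oxazaborole (20 mol %, the enantiomer selected to give adduct (4aS,8aS)-14), HNTf2 (18 mol %), CH2Cl2 (0.02 M), −78 to −20 °C
Reagents that add atoms: none
Why: The boron centre of the oxazaborolidinium ion binds the C9 carbonyl, lowers the LUMO of the vinyl ketone and lets the hindered diene add in a concerted, asynchronous [4+2] process in which C1–C2 forms ahead of the bond to the fully substituted C5; the closest known reactions are oxazaborolidinium-catalysed enantioselective Diels–Alder additions to vinyl ketones and Lewis acid-promoted cyclisations of 1,7,9-decatrien-3-ones. Ring A closes as the cyclohexene of the cycloaddition and ring B as the six-membered ring spanned by the C6–C9 tether, in the endo mode (tether carbonyl under the diene) that Lewis acids favour for this substrate class, which is why the cis-fused adduct, and not the trans ketone, is expected as the direct product. C10 is set by the dienophile face that the catalyst leaves open, and C5 by the endo mode together with the (E) geometry of the tetrasubstituted alkene (tether outside, methyl inside). The step must deliver one fusion mode on one enantioface: since C10 is re-set in step 9, only C5 survives, and an exo adduct formed on the same dienophile face would carry the opposite C5, so 14 is freed by chromatography from any trans-fused adduct before base is applied. High dilution, low temperature and slightly less HNTf2 than oxazaborolidine should keep intermolecular addition, the uncatalysed background and acid isomerisation of the diene down.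

Step 9
Reactants: 14 (4aS,8aS)-4a,5-dimethyl-3,4,4a,7,8,8a-hexahydronaphthalen-1(2H)-one
Product: 15 (4aS,8aR)-4a,5-dimethyl-3,4,4a,7,8,8a-hexahydronaphthalen-1(2H)-one (trans-fused ketone)
Conditions: NaOMe (0.2 equiv), MeOH, rt
Reagents that add atoms: none
Why: reversible enolisation at C10, the only stereocentre next to the ketone, equilibrates the ring fusion (base-mediated epimerisation) towards the trans-decalone, expected to be the more stable isomer as in related angular-methyl 1-decalones, and unchanged 14 is recovered and resubmitted.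

Step 10
Reactants: 16 1,2,4,5-tetramethoxybenzene
Product: 18 2,3,5,6-tetramethoxybenzaldehyde, via aryllithium 17 (not isolated)
Conditions: n-BuLi, THF, 0 °C; DMF, 0 °C to rt; H2O
Reagents that add atoms: N,N-dimethylformamide, CN(C)C=O
Why: directed ortho-lithiation between two methoxy groups, followed by formylation of the aryllithium with DMF.

Step 11
Reactants: 15 (4aS,8aR)-4a,5-dimethyl-3,4,4a,7,8,8a-hexahydronaphthalen-1(2H)-one; 18 2,3,5,6-tetramethoxybenzaldehyde
Product: 19 (2E,4aS,8aR)-4a,5-dimethyl-2-[(2,3,5,6-tetramethoxyphenyl)methylidene]-3,4,4a,7,8,8a-hexahydronaphthalen-1(2H)-one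
Conditions: KOH, EtOH, 60 °C
Reagents that add atoms: none
Why: crossed aldol addition at C8, the only α-methylene, followed by E1cB dehydration (Claisen–Schmidt condensation) should give the (E)-arylidene ketone, and C10, already in its thermodynamic trans configuration, is not put at risk by the base.

Step 12
Reactants: 19 (2E,4aS,8aR)-4a,5-dimethyl-2-[(2,3,5,6-tetramethoxyphenyl)methylidene]-3,4,4a,7,8,8a-hexahydronaphthalen-1(2H)-one
Product: 21 (2R,4aS,8aR)-2,4a,5-trimethyl-2-[(2,3,5,6-tetramethoxyphenyl)methyl]-3,4,4a,7,8,8a-hexahydronaphthalen-1(2H)-one, via lithium enolate 20 (not isolated)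
Conditions: Li, NH3(l), THF, t-BuOH (1 equiv), −78 °C; MeI, −78 to −33 °C
Reagents that add atoms: iodomethane, CI
Why: dissolving-metal reduction of the enone gives the C8=C9 lithium enolate regiospecifically (reductive alkylation), and MeI then attacks C8 along the axial line on the α face, which is stereoelectronically preferred and flanked only by axial hydrogens at C6 and C10, so the methyl group should become axial (α) and the arylmethyl group equatorial (β), setting C8 as R.

Step 13
Reactants: 21 (2R,4aS,8aR)-2,4a,5-trimethyl-2-[(2,3,5,6-tetramethoxyphenyl)methyl]-3,4,4a,7,8,8a-hexahydronaphthalen-1(2H)-one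
Product: 22 1,2,4,5-tetramethoxy-3-{[(2R,4aS,8aS)-2,4a,5-trimethyl-1-methylidene-1,2,3,4,4a,7,8,8a-octahydronaphthalen-2-yl]methyl}benzene
Conditions: Ph3PCH3Br, KOtBu, toluene, 100 °C
Reagents that add atoms: methyltriphenylphosphonium bromide, C[P+](c1ccccc1)(c1ccccc1)c1ccccc1.[Br-]
Why: Wittig methylenation under forcing conditions (excess ylide in hot toluene) converts the hindered C9 ketone into the exocyclic alkene; C10, the only enolisable position, already holds its thermodynamic configuration and C8 is quaternary.

Step 14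
Reactants: 22 1,2,4,5-tetramethoxy-3-{[(2R,4aS,8aS)-2,4a,5-trimethyl-1-methylidene-1,2,3,4,4a,7,8,8a-octahydronaphthalen-2-yl]methyl}benzene
Product: 23 1,2,4,5-tetramethoxy-3-{[(1R,2R,4aS,8aS)-1,2,4a,5-tetramethyl-1,2,3,4,4a,7,8,8a-octahydronaphthalen-2-yl]methyl}benzene
Conditions: H2 (1 atm), PtO2, EtOAc, rt
Reagents that add atoms: none
Why: heterogeneous hydrogenation should saturate the 1,1-disubstituted exocyclic alkene faster than the hindered trisubstituted ring A alkene, and the catalyst surface should reach C9 from the α (equatorial) side because the β side lies under the syn-axial C5 methyl group, so hydrogen enters α and the new methyl group ends up β (axial), setting C9 as R.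

Step 15
Reactants: 23 1,2,4,5-tetramethoxy-3-{[(1R,2R,4aS,8aS)-1,2,4a,5-tetramethyl-1,2,3,4,4a,7,8,8a-octahydronaphthalen-2-yl]methyl}benzene
Product: 24 2,5-dimethoxy-3-{[(1R,2R,4aS,8aS)-1,2,4a,5-tetramethyl-1,2,3,4,4a,7,8,8a-octahydronaphthalen-2-yl]methyl}cyclohexa-2,5-diene-1,4-dione
Conditions: (NH4)2Ce(NO3)6, MeCN/H2O, 0 °C
Reagents that add atoms: water, O
Why: oxidative demethylation of a para-dimethoxy pair by tetravalent cerium (arene radical cation, attack of water, loss of methanol) gives the 2,5-dimethoxy-para-quinone, either para pair leading to the same compound, while the isolated alkene is inert at 0 °C.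

Step 16
Reactants: 24 2,5-dimethoxy-3-{[(1R,2R,4aS,8aS)-1,2,4a,5-tetramethyl-1,2,3,4,4a,7,8,8a-octahydronaphthalen-2-yl]methyl}cyclohexa-2,5-diene-1,4-dione
Product: 25 2-hydroxy-5-methoxy-3-{[(1R,2R,4aS,8aS)-1,2,4a,5-tetramethyl-1,2,3,4,4a,7,8,8a-octahydronaphthalen-2-yl]methyl}cyclohexa-2,5-diene-1,4-dione
Conditions: KOH, MeOH/H2O, rt; 1 M HCl
Reagents that add atoms: potassium hydroxide, [K+].[OH-]
Why: hydroxide adds to the vinylogous ester carbon whose methoxy group is twisted out of conjugation by the neighbouring side chain and expels methoxide (addition–elimination), and the vinylogous carboxylate formed is protected against a second substitution, as is general for 2,5-dimethoxy-3-alkylquinones.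

Step 17
Reactants: 25 2-hydroxy-5-methoxy-3-{[(1R,2R,4aS,8aS)-1,2,4a,5-tetramethyl-1,2,3,4,4a,7,8,8a-octahydronaphthalen-2-yl]methyl}cyclohexa-2,5-diene-1,4-dione
Product: 26 Dysidenone B, methyl (1R,5S)-1-hydroxy-3-methoxy-4-oxo-5-{[(1R,2R,4aS,8aS)-1,2,4a,5-tetramethyl-1,2,3,4,4a,7,8,8a-octahydronaphthalen-2-yl]methyl}cyclopent-2-ene-1-carboxylate
Conditions: NaOMe, MeOH, 50 °C; AcOH
Reagents that add atoms: methanol (as sodium methoxide), CO
Why: in the triketone tautomer of the hydroxyquinone, methoxide adds to the central carbonyl of the vicinal dione (the former enol carbon) and the side-chain carbon shifts from it to the adjacent ketone carbon (benzilic ester rearrangement with ring contraction), which gives the hydroxy ester with the methoxy enone intact; C5' should settle under the basic conditions into the trans arrangement of hydroxyl and side chain, whereas C4' is formed without bias from the distant decalin, so 26 is expected together with the isomer inverted at both ring centres, is separated from it by preparative HPLC, and that isomer is returned to the same conditions for re-equilibration by retro-aldol and aldol steps.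

Compound list
1 | 2-(3-chloropropyl)-1,3-dioxolane | ClCCCC1OCCO1 | starting material
2 | ethyl but-2-ynoate | CCOC(=O)C#CC | starting material
3 | [3-(1,3-dioxolan-2-yl)propyl]magnesium chloride (not isolated) | Cl[Mg]CCCC1OCCO1 | intermediate
4 | [3-(1,3-dioxolan-2-yl)propyl]copper, monovalent copper (not isolated) | [Cu]CCCC1OCCO1 | intermediate
5 | ethyl (2Z)-2-cuprio-6-(1,3-dioxolan-2-yl)-3-methylhex-2-enoate, monovalent copper (not isolated) | CCOC(=O)/C([Cu])=C(/CCCC1OCCO1)C | intermediate
6 | ethyl (2E)-6-(1,3-dioxolan-2-yl)-2,3-dimethylhex-2-enoate | CCOC(=O)/C(C)=C(/CCCC1OCCO1)C | intermediate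
7 | (2E)-6-(1,3-dioxolan-2-yl)-2,3-dimethylhex-2-en-1-ol | OC/C(C)=C(/CCCC1OCCO1)C | intermediate
8 | (2E)-6-(1,3-dioxolan-2-yl)-2,3-dimethylhex-2-enal | O=C/C(C)=C(/CCCC1OCCO1)C | intermediate
9 | 2-[(4E)-4,5-dimethylhepta-4,6-dien-1-yl]-1,3-dioxolane | C=C/C(C)=C(/CCCC1OCCO1)C | intermediate
10 | (5E)-5,6-dimethylocta-5,7-dienal | O=CCCC/C(C)=C(C)/C=C | intermediate
11 | vinylmagnesium bromide | C=C[Mg]Br | starting material
12 | (7E)-7,8-dimethyldeca-1,7,9-trien-3-ol (racemic) | C=CC(O)CCC/C(C)=C(C)/C=C | intermediate
13 | (7E)-7,8-dimethyldeca-1,7,9-trien-3-one | C=CC(=O)CCC/C(C)=C(C)/C=C | intermediate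
14 | (4aS,8aS)-4a,5-dimethyl-3,4,4a,7,8,8a-hexahydronaphthalen-1(2H)-one (cis-fused) | C1CC[C@]2(C)C(C)=CCC[C@@H]2C1=O | intermediate
15 | (4aS,8aR)-4a,5-dimethyl-3,4,4a,7,8,8a-hexahydronaphthalen-1(2H)-one (trans-fused) | C1CC[C@]2(C)C(C)=CCC[C@H]2C1=O | intermediate
16 | 1,2,4,5-tetramethoxybenzene | COc1cc(OC)c(OC)cc1OC | starting material
17 | (2,3,5,6-tetramethoxyphenyl)lithium (not isolated) | [Li]c1c(OC)c(OC)cc(OC)c1OC | intermediate
18 | 2,3,5,6-tetramethoxybenzaldehyde | O=Cc1c(OC)c(OC)cc(OC)c1OC | intermediate
19 | (2E,4aS,8aR)-4a,5-dimethyl-2-[(2,3,5,6-tetramethoxyphenyl)methylidene]-3,4,4a,7,8,8a-hexahydronaphthalen-1(2H)-one | COc1cc(OC)c(OC)c(/C=C2\CC[C@]3(C)C(C)=CCC[C@H]3C2=O)c1OC | intermediate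
20 | lithium (4aS,8aR)-4a,5-dimethyl-2-[(2,3,5,6-tetramethoxyphenyl)methyl]-3,4,4a,7,8,8a-hexahydronaphthalen-1-olate, the C8=C9 enolate (not isolated) | COc1cc(OC)c(OC)c(CC2=C(O[Li])[C@@H]3CCC=C(C)[C@@]3(C)CC2)c1OC | intermediate
21 | (2R,4aS,8aR)-2,4a,5-trimethyl-2-[(2,3,5,6-tetramethoxyphenyl)methyl]-3,4,4a,7,8,8a-hexahydronaphthalen-1(2H)-one | COc1cc(OC)c(OC)c(C[C@@]2(C)CC[C@]3(C)C(C)=CCC[C@H]3C2=O)c1OC | intermediate
22 | 1,2,4,5-tetramethoxy-3-{[(2R,4aS,8aS)-2,4a,5-trimethyl-1-methylidene-1,2,3,4,4a,7,8,8a-octahydronaphthalen-2-yl]methyl}benzene | COc1cc(OC)c(OC)c(C[C@@]2(C)CC[C@]3(C)C(C)=CCC[C@H]3C2=C)c1OC | intermediate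
23 | 1,2,4,5-tetramethoxy-3-{[(1R,2R,4aS,8aS)-1,2,4a,5-tetramethyl-1,2,3,4,4a,7,8,8a-octahydronaphthalen-2-yl]methyl}benzene | COc1cc(OC)c(OC)c(C[C@@]2(C)CC[C@]3(C)C(C)=CCC[C@H]3[C@H]2C)c1OC | intermediate
24 | 2,5-dimethoxy-3-{[(1R,2R,4aS,8aS)-1,2,4a,5-tetramethyl-1,2,3,4,4a,7,8,8a-octahydronaphthalen-2-yl]methyl}cyclohexa-2,5-diene-1,4-dione | COC1=CC(=O)C(OC)=C(C[C@@]2(C)CC[C@]3(C)C(C)=CCC[C@H]3[C@H]2C)C1=O | intermediate
25 | 2-hydroxy-5-methoxy-3-{[(1R,2R,4aS,8aS)-1,2,4a,5-tetramethyl-1,2,3,4,4a,7,8,8a-octahydronaphthalen-2-yl]methyl}cyclohexa-2,5-diene-1,4-dione | COC1=CC(=O)C(O)=C(C[C@@]2(C)CC[C@]3(C)C(C)=CCC[C@H]3[C@H]2C)C1=O | intermediate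
26 | Dysidenone B, methyl (1R,5S)-1-hydroxy-3-methoxy-4-oxo-5-{[(1R,2R,4aS,8aS)-1,2,4a,5-tetramethyl-1,2,3,4,4a,7,8,8a-octahydronaphthalen-2-yl]methyl}cyclopent-2-ene-1-carboxylate | COC(=O)[C@@]1(O)C=C(OC)C(=O)[C@H]1C[C@@]1(C)CC[C@]2(C)C(C)=CCC[C@H]2[C@H]1C | target

Total step count: 17. Longest linear sequence: 16 steps (steps 1–9 and 11–17); step 10 is a one-step side branch.

Steps most likely to fail

1. Step 8. The catalyst may discriminate poorly between the two faces of the boron-bound vinyl ketone, endo and exo closure may compete so that the C5 configuration is split, or the acid may isomerise the diene before it cyclises. Fallback: setting out from 13, ring closure is promoted by the achiral Lewis acid Me2AlCl (CH2Cl2, −78 to 0 °C), which should give the racemic cis-fused ketone F1, and NaOMe in MeOH equilibrates this to the racemic trans-fused ketone F2. NaBH4 in MeOH should reduce F2 from the open α face to the racemic axial alcohol F3 (either carbinol epimer would serve). Esterification with (1S,4R)-camphanic chloride (pyridine, DMAP) gives two diastereomeric esters that are separated by chromatography or crystallisation. The ester of the (1S,4aS,8aR) alcohol, camphanate F4, is saponified (KOH, MeOH/H2O) to the resolved alcohol F5, and Dess–Martin oxidation returns to the route at 15.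

2. Step 17. The 1,2-shift may occur without any facial preference at C4', so that both ring diastereomers form in similar amounts; it may also stall at the unreactive hydroxyquinone anion, and the two esters may resist separation. Fallback: setting out from 25, the rearrangement is run as a benzilic acid rearrangement in hot aqueous KOH, which should give the free acids. The (1R,5S) isomer, hydroxy acid F6, is separated from its ring diastereomer at the acid stage by fractional crystallisation or reverse-phase chromatography. Esterification with TMSCHN2 in toluene/MeOH then returns to the route at 26.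

3. Step 14. Hydrogen may be delivered partly to the β face, the ring A alkene may be saturated as well, or the exocyclic alkene may migrate into the ring before it is reduced. Fallback: setting out from 22, hydroboration with 9-BBN (THF, 65 °C; then NaOH, H2O2) leaves the trisubstituted alkene alone, approaches from the same open α face and should give the primary alcohol F7. Mesylation (MsCl, Et3N, CH2Cl2) gives the mesylate F8, and LiEt3BH (THF, 65 °C) reduces it to the methyl group, returning to the route at 23.

Further compounds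
F1 | step 8 | rac-(4aS,8aS)-4a,5-dimethyl-3,4,4a,7,8,8a-hexahydronaphthalen-1(2H)-one (racemate, relative configuration shown) | C1CC[C@]2(C)C(C)=CCC[C@@H]2C1=O
F2 | step 8 | rac-(4aS,8aR)-4a,5-dimethyl-3,4,4a,7,8,8a-hexahydronaphthalen-1(2H)-one (racemate, relative configuration shown) | C1CC[C@]2(C)C(C)=CCC[C@H]2C1=O
F3 | step 8 | rac-(1S,4aS,8aR)-4a,5-dimethyl-1,2,3,4,4a,7,8,8a-octahydronaphthalen-1-ol (racemate, relative configuration shown) | C1CC[C@]2(C)C(C)=CCC[C@H]2[C@H]1O
F4 | step 8 | (1S,4aS,8aR)-4a,5-dimethyl-1,2,3,4,4a,7,8,8a-octahydronaphthalen-1-yl (1S,4R)-4,7,7-trimethyl-3-oxo-2-oxabicyclo[2.2.1]heptane-1-carboxylate | C1CC[C@]2(C)C(C)=CCC[C@H]2[C@H]1OC(=O)[C@@]34CC[C@@](C)(C(=O)O3)C4(C)C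
F5 | step 8 | (1S,4aS,8aR)-4a,5-dimethyl-1,2,3,4,4a,7,8,8a-octahydronaphthalen-1-ol | C1CC[C@]2(C)C(C)=CCC[C@H]2[C@H]1O
F6 | step 17 | (1R,5S)-1-hydroxy-3-methoxy-4-oxo-5-{[(1R,2R,4aS,8aS)-1,2,4a,5-tetramethyl-1,2,3,4,4a,7,8,8a-octahydronaphthalen-2-yl]methyl}cyclopent-2-ene-1-carboxylic acid | OC(=O)[C@@]1(O)C=C(OC)C(=O)[C@H]1C[C@@]1(C)CC[C@]2(C)C(C)=CCC[C@H]2[C@H]1C
F7 | step 14 | {(1R,2R,4aS,8aS)-2,4a,5-trimethyl-2-[(2,3,5,6-tetramethoxyphenyl)methyl]-1,2,3,4,4a,7,8,8a-octahydronaphthalen-1-yl}methanol | COc1cc(OC)c(OC)c(C[C@@]2(C)CC[C@]3(C)C(C)=CCC[C@H]3[C@H]2CO)c1OC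
F8 | step 14 | {(1R,2R,4aS,8aS)-2,4a,5-trimethyl-2-[(2,3,5,6-tetramethoxyphenyl)methyl]-1,2,3,4,4a,7,8,8a-octahydronaphthalen-1-yl}methyl methanesulfonate | COc1cc(OC)c(OC)c(C[C@@]2(C)CC[C@]3(C)C(C)=CCC[C@H]3[C@H]2COS(C)(=O)=O)c1OC
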